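**Two rates.** If two charges of starting material make target about equally fast, one being 3.00 times the other, then the rate is no plain proportion of the charge.

| setting | ash | oak | elm | birch | cedar |
|---|---|---|---|---|---|
| starting material | 0.400 M | 0.400 M | 0.400 M | 1.20 M | 0.160 M |
| free catalyst | 8.00 × 10⁻⁴ M | 8.00 × 10⁻⁴ M | 0.00160 M | 8.00 × 10⁻⁴ M | 8.00 × 10⁻⁴ M |
| target |  | 0.120 M |  |  |  |
| time |  |  |  |  | 50 min |

| run | time / min | [target] / M |
|---|---|---|
| ash run | 2.8 | 0.0225 |
| ash run | 8.6 | 0.0660 |
| ash run | 16 | 0.1177 |
| ash run | 26 | 0.1733 |
| ash run | 37 | 0.2233 |
| ash run | 50 | 0.2680 |
| oak run | 2.8 | 0.1430 |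
| oak run | 8.6 | 0.1871 |
| oak run | 16 | 0.2356 |
| oak run | 26 | 0.2934 |
| oak run | 37 | 0.3457 |
| oak run | 50 | 0.3857 |
| elm run | 2.8 | 0.0869 |
| elm run | 8.6 | 0.2310 |
| elm run | 16 | 0.3328 |
| elm run | 26 | 0.3741 |
| elm run | 37 | 0.3813 |
| elm run | 50 | 0.3841 |
| birch run | 2.8 | 0.0259 |
| birch run | 8.6 | 0.0731 |
| birch run | 16 | 0.1338 |
| birch run | 26 | 0.2104 |
| birch run | 37 | 0.2896 |
| birch run | 50 | 0.3692 |

(scatter of a reading: 0.001 M)

- reaction order in [free catalyst] at the outset, round the charge of the ash run, defined at two percent of the starting material turned into target
- reaction order in [starting material] at the outset, round the charge of the ash run, defined at two percent of the starting material turned into target (one fixed amount of target, the same in the runs compared)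
- target in the cedar run at 50 min, as a share of the starting material charged

- Overall: starting material -> target, with free catalyst as catalyst.
- Constant volume, constant temperature.
- The analysis sees a species whether free or bound.
- An order is taken over about fifteen percent of the charge, up and down.

**Time removed.** Dividing one run's early reading by another's, taken at the same moment, removes time. Against ash, birch stands at 1.11 times the target at 8.6 min, which is close to level. Against ash, elm with twice the catalyst stands at 3.86 times the target at 2.8 min, a reading that gives an order of 1.95.

**The crest.** Suppose that starting material holds some catalyst, so that the free share shrinks as the level rises. With levels counted as fractions of the ash charge, the rate climbs, crests and falls, and two levels of equal rate have the crest as their geometric mean. Taking birch and ash as level, this crest level, where target forms fastest on that supposition, is 1.73 ash charges. The order in starting material at the ash charge is then crest minus level over crest plus level, 0.267.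

**Cedar reckoned.** The pseudo-first-order time constant, starting material over rate, grows as the square of crest plus level. Ash, from its first reading, has 49.8 min. Cedar, taken at half its charge, has 24.9 min, so 86.6% of it turns in 50 min. Elm's last reading stands 3.98% short of its charge. Assuming the same shortfall for cedar, this reckoning gives 83.1%.

The forecast gave 1.95 in free catalyst, 0.1 in starting material and 92% for cedar, as though something arriving with the charge “ties up catalyst”, and its cedar share is what a power-law fit gives.

**The result.** Cedar gives 82.5%, with orders 2.0 in free catalyst and 0.31 in starting material. Its target does not turn on the passing of free catalyst into spent catalyst.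

    free catalyst + starting material ⇌ catalyst-substrate complex, settled at all times (1.360 M⁻¹)
    catalyst-substrate complex + free catalyst → target + 2 free catalyst (55800 M⁻¹ min⁻¹)
    free catalyst + starting material → spent catalyst + starting material (0.007740 M⁻¹ min⁻¹)
    2 starting material → homo dimer (0.01152 M⁻¹ min⁻¹)

Birch starts past the crest. The crest rate, 0.00867 M min⁻¹, would make a quarter of the birch charge in 34.6 min, and birch took longer, 38.6 min.

The earlier runs and the new flask come from a simulation from invented constants.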